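The seven-membered ring is numbered C1 (anisoyloxy), C2, C3 (methyl), C4, C5 (acetoxy), C6 (quaternary), C10; the five-membered ring is C6–C10, with C9 the isopropyl carbinol. The route rests on breaking C5–C6. A thermal Cope rearrangement of a cis-divinylcyclopropane (ring C1–C2–C3, arms C4=C5 and C10=C6) closes the seven-membered ring, sets C5 and C6 together, and leaves the C3=C4 alkene and a masked C1 ketone. It exploits the vicinal sp3 pair C5/C6 lying between that alkene and the C1 oxygen. The precursor carries a Z-enol acetate, and a diisopropylsilylene ties the C1 and C9 oxygens, holding the cyclopentenyl arm in the reactive orientation.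

Key step: step 9

Assumption: (S)-(+)-terpinen-4-ol (1) is used as enantiopure material; a lot of lower enantiomeric purity would be upgraded first, because C9 is the only source of absolute configuration.

Atom labels C1–C10, O1 (on C1) and O9 (on C9) below follow the numbering of the first paragraph.

Step 1
Reactants: 1 (S)-(+)-terpinen-4-ol
Product: 2 triethyl{[(1S)-4-methyl-1-(propan-2-yl)cyclohex-3-en-1-yl]oxy}silane
Conditions: Et3SiOTf, 2,6-lutidine, CH2Cl2, 0 °C
Reagents that add atoms: triethylsilyl trifluoromethanesulfonate, CC[Si](CC)(CC)OS(=O)(=O)C(F)(F)F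
Why: Silyl triflate silylation of a hindered tertiary alcohol is standard; the ether keeps this oxygen from being lost in the aldol condensation of step 3, and the stereocentre is not touched.

Step 2
Reactants: 2 triethyl{[(1S)-4-methyl-1-(propan-2-yl)cyclohex-3-en-1-yl]oxy}silane
Product: 4 (3S)-6-oxo-3-(propan-2-yl)-3-[(triethylsilyl)oxy]heptanal, via ozonide 3 (not isolated)
Conditions: O3, CH2Cl2, −78 °C; then PPh3, −78 °C → rt
Reagents that add atoms: ozone, [O-][O+]=O
Why: Ozonolysis with reductive work-up cleaves the only alkene to the keto aldehyde and leaves the future C9 centre untouched.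

Step 3
Reactants: 4 (3S)-6-oxo-3-(propan-2-yl)-3-[(triethylsilyl)oxy]heptanal
Product: 5 (5R)-2-methyl-5-(propan-2-yl)-5-[(triethylsilyl)oxy]cyclopent-1-ene-1-carbaldehyde
Conditions: piperidine, AcOH (cat.), toluene, 60 °C
Reagents that add atoms: none
Why: Amine-salt-mediated intramolecular aldol condensation in which the aldehyde enamine attacks the methyl ketone (five-membered ring) and the new tertiary hydroxyl, not the silyl ether, should be lost to give the conjugated enal with C10=C6 in place.

Step 4
Reactants: 5 (5R)-2-methyl-5-(propan-2-yl)-5-[(triethylsilyl)oxy]cyclopent-1-ene-1-carbaldehyde; 6 3-bromobut-1-yne (racemic)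
Product: 8 (1R)-2-(1-hydroxy-2-methylbut-3-yn-1-yl)-3-methyl-1-(propan-2-yl)cyclopent-2-en-1-ol (mixture at the two side-chain centres), via silyl ether 7 (not isolated)
Conditions: In powder, THF/sat. aq NH4Cl, rt; then Bu4NF, THF, 0 °C → rt
Reagents that add atoms: none
Why: Barbier-type propargylation in which the allenylindium from 6 adds through its γ-carbon (SE2') to give the homopropargylic alcohol, after which fluoride removes the triethylsilyl group; the two new centres form unselectively and are erased in steps 5 and 6.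

Step 5
Reactants: 8 (1R)-2-(1-hydroxy-2-methylbut-3-yn-1-yl)-3-methyl-1-(propan-2-yl)cyclopent-2-en-1-ol
Product: 9 1-[(5R)-5-hydroxy-2-methyl-5-(propan-2-yl)cyclopent-1-en-1-yl]-2-methylbut-3-yn-1-one (epimers at C3; used crude)
Conditions: Dess–Martin periodinane, NaHCO3, CH2Cl2, 0 °C
Reagents that add atoms: none
Why: Dess–Martin oxidation of the secondary allylic alcohol, with the tertiary alcohol inert and the buffer guarding against ionisation and alkyne-to-allene isomerisation.

Step 6
Reactants: 9 1-[(5R)-5-hydroxy-2-methyl-5-(propan-2-yl)cyclopent-1-en-1-yl]-2-methylbut-3-yn-1-one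
Product: 10 (4E,7aR)-4-(but-3-yn-2-ylidene)-5-methyl-2,2,7a-tri(propan-2-yl)-4,6,7,7a-tetrahydrocyclopenta[d][1,3,2]dioxasiline (cyclic silyl dienol ether: Si bridges O1 and O9, C1=C3 exocyclic, ethynyl cis to C10)
Conditions: iPr2Si(OTf)2, Et3N, CH2Cl2, −78 → 0 °C
Reagents that add atoms: di(propan-2-yl)silanediyl bis(trifluoromethanesulfonate), CC(C)[Si](OS(=O)(=O)C(F)(F)F)(OS(=O)(=O)C(F)(F)F)C(C)C
Why: Silyl triflate/amine enol silylation of a β-hydroxy ketone with ring closure onto the C9 hydroxyl to the six-membered dioxasiline; only C3 can be deprotonated, and the E enol ether (methyl cis to O1, slim ethynyl cis to the crowded C10) is the less strained isomer and the one expected.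

Step 7
Reactants: 10 (4E,7aR)-4-(but-3-yn-2-ylidene)-5-methyl-2,2,7a-tri(propan-2-yl)-4,6,7,7a-tetrahydrocyclopenta[d][1,3,2]dioxasiline
Product: 11 (1S,2R,7a'R)-2-ethynyl-2,5'-dimethyl-2',2',7a'-tri(propan-2-yl)-6',7'-dihydro-7a'H-spiro[cyclopropane-1,4'-cyclopenta[d][1,3,2]dioxasiline] (cyclopropane C1–C2–C3 spiro at C1; ethynyl cis to C10, methyl cis to O1; C1 S, C3 R, C9 R)
Conditions: Et2Zn, CH2I2, CH2Cl2, 0 °C → rt
Reagents that add atoms: diiodomethane, ICI
Why: Simmons–Smith (Furukawa) cyclopropanation of the electron-rich silyl enol ether in preference to the tetrasubstituted cyclopentene and the alkyne; stereospecific syn addition turns the E geometry into the cis relation of ethynyl and cyclopentenyl, and methylene should add to the face of the silacycle anti to the pseudo-axial C9 isopropyl group, which sets C1 (S) and C3 (R).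

Step 8
Reactants: 11 (1S,2R,7a'R)-2-ethynyl-2,5'-dimethyl-2',2',7a'-tri(propan-2-yl)-6',7'-dihydro-7a'H-spiro[cyclopropane-1,4'-cyclopenta[d][1,3,2]dioxasiline]
Product: 12 (Z)-2-[(1S,2R,7a'R)-2,5'-dimethyl-2',2',7a'-tri(propan-2-yl)-6',7'-dihydro-7a'H-spiro[cyclopropane-1,4'-cyclopenta[d][1,3,2]dioxasilin]-2-yl]ethenyl acetate (the cis-divinylcyclopropane)
Conditions: [RuCl2(p-cymene)]2 (cat.), P(4-ClC6H4)3, DMAP, AcOH, toluene, 60 °C
Reagents that add atoms: acetic acid, CC(=O)O
Why: Ruthenium-catalysed anti-Markovnikov hydro-acyloxylation of a terminal alkyne through a ruthenium vinylidene, which with this phosphine/DMAP combination gives the Z enol ester; the nearly neutral medium should spare the silacycle and the cyclopropane, and the temperature is kept below that of step 9.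

Step 9
Reactants: 12 (Z)-2-[(1S,2R,7a'R)-2,5'-dimethyl-2',2',7a'-tri(propan-2-yl)-6',7'-dihydro-7a'H-spiro[cyclopropane-1,4'-cyclopenta[d][1,3,2]dioxasilin]-2-yl]ethenyl acetate
Product: 13 silylene-bridged bicyclo[5.3.0]decadiene: C1=C10 enol ether and C9 oxygen joined through Si(iPr)2, C3=C4 alkene, (5S)-acetoxy cis to the (6S)-methyl, (9R)-isopropyl
Conditions: toluene (degassed), 120 °C, sealed base-washed tube
Reagents that add atoms: none
Why: Concerted [3,3]-sigmatropic (Cope) rearrangement of a cis-1,2-dialkenylcyclopropane through the boat transition state with both arms over the three-membered ring; the closest known reaction type is the cis-divinylcyclopropane to cyclohepta-1,4-diene rearrangement, including siloxy-substituted cases and cases that create quaternary centres. The seven-membered ring closes by σ-bond formation between the arm termini C5 and C6 while the strained C1–C3 bond breaks, so the three-membered ring opens into the C1–C2–C3 segment of the new ring. C6 is controlled by the cyclopropane configuration: C3 sits on the cyclopentene face syn to the C9 isopropyl group, C5 therefore bonds to that face and the inward methyl ends on the other (C6 S). C5 is controlled by the Z enol acetate geometry, which places the inward acetoxy group cis to the C6 methyl (C5 S). The step needs the boat (endo,endo) pathway and cis arms; the silylene tether holds O1 syn to C9 and so keeps C10=C6 under the cyclopropane, and step 7 supplies the cis relation. Strain release drives the reaction and should offset the two inward substituents.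

Step 10
Reactants: 13 silylene-bridged bicyclo[5.3.0]decadiene
Product: 14 (5S,6S,9R)-5-acetoxy-9-hydroxy-3,6-dimethyl-9-(propan-2-yl)bicyclo[5.3.0]dec-3-en-1-one as the mixture of C10 epimers
Conditions: HF·pyridine, pyridine, THF, 0 °C
Reagents that add atoms: none
Why: Fluoride cleaves both Si–O bonds and the freed enol ketonises; the proton is expected to reach C10 mainly from the convex face (anti to the isopropyl group), so the ring fusion is not yet secured and the mixture is carried on.

Step 11
Reactants: 14 (5S,6S,9R)-5-acetoxy-9-hydroxy-3,6-dimethyl-9-(propan-2-yl)bicyclo[5.3.0]dec-3-en-1-one (C10 epimers)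
Product: 15 (5S,6S,9R,10R)-5-acetoxy-9-hydroxy-3,6-dimethyl-9-(propan-2-yl)bicyclo[5.3.0]dec-3-en-1-one (trans ring fusion: C10–H trans to the C6 methyl, cis to the isopropyl group)
Conditions: DBU (cat.), toluene, 0 °C, short contact
Reagents that add atoms: none
Why: Base-mediated epimerisation through the C1/C10 enolate under thermodynamic control; the trans-fused epimer keeps C1 anti to the C9 isopropyl group and allows the C9–OH···O=C1 hydrogen bond, so it should dominate at equilibrium.

Step 12
Reactants: 15 (5S,6S,9R,10R)-5-acetoxy-9-hydroxy-3,6-dimethyl-9-(propan-2-yl)bicyclo[5.3.0]dec-3-en-1-one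
Product: 16 (1S,5S,6S,9R,10S)-5-acetoxy-3,6-dimethyl-9-(propan-2-yl)bicyclo[5.3.0]dec-3-ene-1,9-diol (C1–OH trans to C9–OH)
Conditions: Me4NBH(OAc)3, MeCN/AcOH, −20 °C
Reagents that add atoms: none
Why: Hydroxyl-directed (Evans–Saksena) reduction in which the C9 hydroxyl exchanges onto boron and hydride is delivered intramolecularly to the carbonyl face syn to that oxygen, giving the 1,3-anti diol with C1 (S); ester and alkene are inert.

Step 13
Reactants: 16 (1S,5S,6S,9R,10S)-5-acetoxy-3,6-dimethyl-9-(propan-2-yl)bicyclo[5.3.0]dec-3-ene-1,9-diol; 17 4-methoxybenzoyl chloride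
Product: 18 CNP0256979.3, (1S,5S,6S,9R,10S)-5-acetoxy-9-hydroxy-3,6-dimethyl-9-(propan-2-yl)bicyclo[5.3.0]dec-3-en-1-yl 4-methoxybenzoate
Conditions: Et3N, DMAP, CH2Cl2, 0 °C → rt
Reagents that add atoms: none
Why: DMAP-catalysed acylation of the only secondary hydroxyl; the tertiary C9 hydroxyl does not react and no stereocentre is touched.

Compound list
1 | (S)-(+)-terpinen-4-ol, (1S)-4-methyl-1-(propan-2-yl)cyclohex-3-en-1-ol | CC1=CC[C@](O)(C(C)C)CC1 | starting material
2 | triethyl{[(1S)-4-methyl-1-(propan-2-yl)cyclohex-3-en-1-yl]oxy}silane | CC1=CC[C@](O[Si](CC)(CC)CC)(C(C)C)CC1 | intermediate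
3 | ozonide of 2 (1,2,4-trioxolane across the former alkene carbons, new centres unselective; not isolated) | CC12OOC(O1)C[C@](O[Si](CC)(CC)CC)(C(C)C)CC2 | intermediate
4 | (3S)-6-oxo-3-(propan-2-yl)-3-[(triethylsilyl)oxy]heptanal | CC(=O)CC[C@@](O[Si](CC)(CC)CC)(C(C)C)CC=O | intermediate
5 | (5R)-2-methyl-5-(propan-2-yl)-5-[(triethylsilyl)oxy]cyclopent-1-ene-1-carbaldehyde | CC1=C(C=O)[C@](O[Si](CC)(CC)CC)(C(C)C)CC1 | intermediate
6 | 3-bromobut-1-yne (racemic) | CC(Br)C#C | starting material
7 | 2-methyl-1-[(5R)-2-methyl-5-(propan-2-yl)-5-(triethylsilyloxy)cyclopent-1-en-1-yl]but-3-yn-1-ol (diastereomer mixture; not isolated) | C#CC(C)C(O)C1=C(C)CC[C@@]1(O[Si](CC)(CC)CC)C(C)C | intermediate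
8 | (1R)-2-(1-hydroxy-2-methylbut-3-yn-1-yl)-3-methyl-1-(propan-2-yl)cyclopent-2-en-1-ol (diastereomer mixture) | C#CC(C)C(O)C1=C(C)CC[C@@]1(O)C(C)C | intermediate
9 | 1-[(5R)-5-hydroxy-2-methyl-5-(propan-2-yl)cyclopent-1-en-1-yl]-2-methylbut-3-yn-1-one | C#CC(C)C(=O)C1=C(C)CC[C@@]1(O)C(C)C | intermediate
10 | (4E,7aR)-4-(but-3-yn-2-ylidene)-5-methyl-2,2,7a-tri(propan-2-yl)-4,6,7,7a-tetrahydrocyclopenta[d][1,3,2]dioxasiline | C#C/C(C)=C1\C2=C(C)CC[C@]2(C(C)C)O[Si](C(C)C)(C(C)C)O1 | intermediate
11 | (1S,2R,7a'R)-2-ethynyl-2,5'-dimethyl-2',2',7a'-tri(propan-2-yl)-6',7'-dihydro-7a'H-spiro[cyclopropane-1,4'-cyclopenta[d][1,3,2]dioxasiline] | C#C[C@@]1(C)C[C@@]12C3=C(C)CC[C@]3(C(C)C)O[Si](C(C)C)(C(C)C)O2 | intermediate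
12 | (Z)-2-[(1S,2R,7a'R)-2,5'-dimethyl-2',2',7a'-tri(propan-2-yl)-6',7'-dihydro-7a'H-spiro[cyclopropane-1,4'-cyclopenta[d][1,3,2]dioxasilin]-2-yl]ethenyl acetate (key-step precursor) | CC(=O)O/C=C\[C@@]1(C)C[C@@]12C3=C(C)CC[C@]3(C(C)C)O[Si](C(C)C)(C(C)C)O2 | intermediate
13 | silylene-bridged Cope product: C1=C10 enol ether and O9 joined by Si(iPr)2, C3=C4 alkene, (5S)-acetoxy, (6S)-methyl, (9R)-isopropyl | CC(C)[Si]1(C(C)C)OC2=C3[C@](O1)(C(C)C)CC[C@]3(C)[C@@H](OC(C)=O)C=C(C)C2 | intermediate
14 | (5S,6S,9R)-5-acetoxy-9-hydroxy-3,6-dimethyl-9-(propan-2-yl)bicyclo[5.3.0]dec-3-en-1-one, C10 epimer mixture | CC(=O)O[C@H]1C=C(C)CC(=O)C2[C@](O)(C(C)C)CC[C@]12C | intermediate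
15 | (5S,6S,9R,10R)-5-acetoxy-9-hydroxy-3,6-dimethyl-9-(propan-2-yl)bicyclo[5.3.0]dec-3-en-1-one (trans-fused) | CC(=O)O[C@H]1C=C(C)CC(=O)[C@H]2[C@](O)(C(C)C)CC[C@]12C | intermediate
16 | (1S,5S,6S,9R,10S)-5-acetoxy-3,6-dimethyl-9-(propan-2-yl)bicyclo[5.3.0]dec-3-ene-1,9-diol | CC(=O)O[C@H]1C=C(C)C[C@H](O)[C@H]2[C@](O)(C(C)C)CC[C@]12C | intermediate
17 | 4-methoxybenzoyl chloride | COc1ccc(C(Cl)=O)cc1 | starting material
18 | CNP0256979.3 | COc1ccc(C(=O)O[C@H]2CC(C)=C[C@H](OC(C)=O)[C@@]3(C)CC[C@@](O)(C(C)C)[C@H]23)cc1 | target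

Total steps: 13. Longest linear sequence: 13 steps (1 → 18); 6 and 17 are bought.

Steps most likely to fail

Step 9. The boat transition state has two inward groups and the isopropyl group next to C10. Compression may slow the rearrangement until one-centre epimerisation of the cyclopropane or thermal loss of the enol ester competes. The fallback takes the oxygen out of the inward position and sets out from 11.
- Hydroboration with pinacolborane and Cp2ZrHCl (cat.) should give the (E)-alkenyl pinacol boronate F1.
- Heating F1 (one inward substituent only) should give the allylic boronate F2, with boron trans to the C6 methyl.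
- NaBO3·4H2O in THF/water should oxidise it with retention to the C5-epimeric allylic alcohol F3.
- Dess–Martin periodinane should give the enone F4.
- iBu2AlH in toluene at −78 °C should deliver hydride to the carbonyl face opposite the angular methyl and give the allylic alcohol F5 with the natural C5 configuration.
- Ac2O, DMAP and pyridine return the route to 13.

Step 11. Enolisation towards C2 is easier than at C10, so vinylogous elimination of the allylic acetate or migration of the C3=C4 alkene into conjugation may outrun the epimerisation. The fallback removes the leaving group before equilibration and sets out from 14.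
- K2CO3 in MeOH at 0 °C should cleave the acetate and equilibrate C10 in one operation, giving the trans-fused dihydroxy ketone F6.
- Ac2O and pyridine should acetylate its only secondary hydroxyl and return the route to 15.

Step 7. The twisted diene may expose the enol ether face syn to the isopropyl group, so methylene transfer could show poor facial selectivity. The fallback replaces steric control by hydroxyl direction and sets out from 9.
- iPr3SiOTf and Et3N at −78 °C should silylate only the enol oxygen and give the triisopropylsilyl dienol ether F7 with the tertiary hydroxyl free.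
- Et2Zn and CH2I2 should form the zinc alkoxide, which delivers methylene to the face it can reach in the rotamer that keeps C3 away from the isopropyl group, giving the cyclopropyl silyl ether F8 with the same configuration as 11.
- Bu4NF buffered with AcOH should free the cyclopropanol F9.
- iPr2Si(OTf)2 and 2,6-lutidine close the silacycle and return the route to 11.

Further compounds
F1 | step 9 | (E)-alkenyl pinacol boronate of the spiro cyclopropane | CC1(C)OB(/C=C/[C@@]2(C)C[C@@]23C4=C(C)CC[C@]4(C(C)C)O[Si](C(C)C)(C(C)C)O3)OC1(C)C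
F2 | step 9 | allylic boronate, boron at C5 trans to the C6 methyl | CC(C)[Si]1(C(C)C)OC2=C3[C@](O1)(C(C)C)CC[C@]3(C)[C@H](B4OC(C)(C)C(C)(C)O4)C=C(C)C2
F3 | step 9 | C5-epimeric allylic alcohol | CC(C)[Si]1(C(C)C)OC2=C3[C@](O1)(C(C)C)CC[C@]3(C)[C@H](O)C=C(C)C2
F4 | step 9 | C5 enone | CC(C)[Si]1(C(C)C)OC2=C3[C@](O1)(C(C)C)CC[C@]3(C)C(=O)C=C(C)C2
F5 | step 9 | allylic alcohol with natural C5 configuration | CC(C)[Si]1(C(C)C)OC2=C3[C@](O1)(C(C)C)CC[C@]3(C)[C@@H](O)C=C(C)C2
F6 | step 11 | trans-fused 5,9-dihydroxy ketone | O[C@H]1C=C(C)CC(=O)[C@H]2[C@](O)(C(C)C)CC[C@]12C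
F7 | step 7 | triisopropylsilyl dienol ether with free C9 hydroxyl | C#C/C(C)=C(/O[Si](C(C)C)(C(C)C)C(C)C)C1=C(C)CC[C@@]1(O)C(C)C
F8 | step 7 | cyclopropyl triisopropylsilyl ether with free C9 hydroxyl | C#C[C@@]1(C)C[C@@]1(O[Si](C(C)C)(C(C)C)C(C)C)C2=C(C)CC[C@@]2(O)C(C)C
F9 | step 7 | cyclopropanol diol | C#C[C@@]1(C)C[C@@]1(O)C2=C(C)CC[C@@]2(O)C(C)C
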